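The furanone ring is disconnected at the bond between the bromine-bearing ring carbon C4 and the ylidene-bearing ring carbon C5. The key step is a 5-exo Heck cyclisation of an acyclic vinyl ester of a 3,3-dibromoacrylic acid. One bromine of the CBr2 group is spent to join C4 to the oxygen-bearing vinyl carbon, the other stays as the C4–Br of the target, and β-hydride elimination leaves the exocyclic C5=C6 alkene. It exploits two features of the ring: C4 is a brominated sp2 carbon and C5 is an enol-ester carbon between ring oxygen O1 and exocyclic C6. Bromination–dehydrobromination at C6 finishes the target; the C1′ acetoxy stereocentre comes from a catalytic asymmetric diazoacetate aldol.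

Key step: step 7

Remark on numbering: ring atoms are O1, C2 (lactone carbonyl), C3 (bearing the side chain), C4 (bearing bromine) and C5 (bearing exocyclic C6); C1′ is the acetoxy carbinol carbon. The target is the (R),(Z) isomer.

Assumption: (S,S)-ProPhenol is written in step 1 on the assumption that this antipode delivers the (R)-carbinol. The configuration of 3 is to be checked as its Mosher ester, and the (R,R)-ligand is used instead if the sense is the opposite.

Step 1
Reactants: 1 butanal; 2 tert-butyl diazoacetate
Product: 3 tert-butyl (3R)-2-diazo-3-hydroxyhexanoate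
Conditions: Bu2Mg (10 mol %), (S,S)-ProPhenol [2,6-bis{[(2S)-2-(hydroxydiphenylmethyl)pyrrolidin-1-yl]methyl}-4-methylphenol] (5 mol %), cis-cyclopentane-1,2-diol (5 mol %), THF, −20 °C
Reagents that add atoms: none
Why: Direct catalytic asymmetric aldol addition of a diazoacetate (dinuclear magnesium–ProPhenol catalysis): the magnesium-bound diazo ester adds to the aldehyde inside the chiral pocket of the ligand, so the C1′ carbinol centre is set by catalyst control.

Step 2
Reactants: 3 tert-butyl (3R)-2-diazo-3-hydroxyhexanoate
Product: 4 tert-butyl (3R)-3-acetoxy-2-diazohexanoate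
Conditions: Ac2O, pyridine, DMAP (cat.), CH2Cl2, 0 °C
Reagents that add atoms: acetic anhydride, CC(=O)OC(C)=O
Why: Base-mediated O-acetylation (DMAP-catalysed nucleophilic acyl substitution) proceeds without touching the diazo ester or the configuration at C1′.

Step 3
Reactants: 4 tert-butyl (3R)-3-acetoxy-2-diazohexanoate
Product: 5 tert-butyl (3R)-3-acetoxy-2-oxohexanoate
Conditions: dimethyldioxirane (acetone solution, 1.1 equiv), CH2Cl2, −78 to 0 °C; concentrate and use crude
Reagents that add atoms: dimethyldioxirane, CC1(C)OO1
Why: Diazo-to-carbonyl oxidation: the electrophilic oxygen of dimethyldioxirane is transferred to the nucleophilic diazo carbon with loss of N2 under neutral conditions that do not enolise the new α-acetoxy ketone.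

Step 4
Reactants: 5 tert-butyl (3R)-3-acetoxy-2-oxohexanoate
Product: 6 tert-butyl (3R)-3-acetoxy-2-(dibromomethylidene)hexanoate
Conditions: CBr4 (2 equiv), PPh3 (2 equiv), Zn dust (2 equiv), CH2Cl2, rt (ylide pre-formed); then 5, 0 °C
Reagents that add atoms: carbon tetrabromide, BrC(Br)(Br)Br
Why: Ramirez dibromo-olefination (the Wittig stage of the Corey–Fuchs sequence): the pre-formed ylide Ph3P=CBr2 attacks the strongly electrophilic α-keto ester carbonyl under neutral zinc-modified conditions, the CBr2 terminus has no E/Z issue, and the C1′ centre becomes allylic and no longer enolisable.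

Step 5
Reactants: 6 tert-butyl (3R)-3-acetoxy-2-(dibromomethylidene)hexanoate
Product: 7 (3R)-3-acetoxy-2-(dibromomethylidene)hexanoic acid
Conditions: CF3CO2H/CH2Cl2 (1:4), 0 °C to rt
Reagents that add atoms: none
Why: Acidolysis of the tert-butyl ester (E1 loss of isobutene) leaves the secondary acetate and the vinylic bromides untouched.

Step 6
Reactants: 7 (3R)-3-acetoxy-2-(dibromomethylidene)hexanoic acid
Product: 8 ethenyl (3R)-3-acetoxy-2-(dibromomethylidene)hexanoate
Conditions: vinyl acetate (solvent), Pd(OAc)2 (5 mol %), KOH (10 mol %), rt
Reagents that add atoms: vinyl acetate, C=COC(C)=O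
Why: Transvinylation catalysed by divalent palladium (acyloxypalladation of vinyl acetate followed by β-acetoxy elimination), driven by the solvent excess of vinyl acetate; divalent palladium does not insert into the C–Br bonds.

Step 7
Reactants: 8 ethenyl (3R)-3-acetoxy-2-(dibromomethylidene)hexanoate
Product: 9 (1R)-1-(4-bromo-5-methylidene-2-oxo-2,5-dihydrofuran-3-yl)butyl acetate
Conditions: Pd(OAc)2 (10 mol %), PPh3 (25 mol %), Ag2CO3 (1.2 equiv), MeCN (0.01 M), 60 °C; product taken on without storage
Reagents that add atoms: none
Why: Intramolecular Mizoroki–Heck reaction: zerovalent palladium inserts into the C–Br bond cis to the ester (the less hindered one, trans to the 1-acetoxybutyl group), silver removes bromide, the cationic vinylpalladium adds syn across the vinyl-ester C=C with C4 bonding to the oxygen-bearing carbon C5, and β-hydride elimination of the C5–H gives the exocyclic C5=C6 alkene. The closest known reaction types are Heck cyclisations of 1,1-dibromoalkenes that keep the second bromine and the internal (oxygen-bearing carbon) Heck vinylation of enol esters under cationic conditions. The furanone ring closes in the 5-exo-trig mode; the 6-endo mode to a pyranone is disfavoured by the three-atom planar tether and by the polarity of the enol ester. No stereocentre is created, and the C1′ centre, now allylic and non-enolisable, is not touched. The step needs reaction at one bromine only, which is helped because only the palladium species cis to the ester can cyclise and high dilution limits further reaction of the product. It also needs β-hydride instead of β-acyloxy elimination from the alkylpalladium, which the halide-free cationic regime and the conjugation gained in the diene lactone favour.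

Step 8
Reactants: 9 (1R)-1-(4-bromo-5-methylidene-2-oxo-2,5-dihydrofuran-3-yl)butyl acetate
Product: 11 (1R)-1-[(5Z)-4-bromo-5-(bromomethylidene)-2-oxo-2,5-dihydrofuran-3-yl]butyl acetate, via tribromolactone 10 (not isolated)
Conditions: Br2 (1.05 equiv), CH2Cl2, −78 to 0 °C, dark; then Et3N (1.5 equiv), 0 °C
Reagents that add atoms: bromine, BrBr
Why: Bromination–dehydrobromination: Br2 adds to the electron-rich exocyclic enol-ester alkene and Et3N then removes HBr (C5–Br with a C6–H), giving the Z bromomethylidene because the E isomer would press the C6 bromine against the C4 bromine.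

Compound list
1 | butanal | CCCC=O | starting material
2 | tert-butyl diazoacetate | [N-]=[N+]=CC(=O)OC(C)(C)C | starting material
3 | tert-butyl (3R)-2-diazo-3-hydroxyhexanoate | CCC[C@@H](O)C(=[N+]=[N-])C(=O)OC(C)(C)C | intermediate
4 | tert-butyl (3R)-3-acetoxy-2-diazohexanoate | CCC[C@@H](OC(C)=O)C(=[N+]=[N-])C(=O)OC(C)(C)C | intermediate
5 | tert-butyl (3R)-3-acetoxy-2-oxohexanoate | CCC[C@@H](OC(C)=O)C(=O)C(=O)OC(C)(C)C | intermediate
6 | tert-butyl (3R)-3-acetoxy-2-(dibromomethylidene)hexanoate | CCC[C@@H](OC(C)=O)C(=C(Br)Br)C(=O)OC(C)(C)C | intermediate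
7 | (3R)-3-acetoxy-2-(dibromomethylidene)hexanoic acid | CCC[C@@H](OC(C)=O)C(=C(Br)Br)C(=O)O | intermediate
8 | ethenyl (3R)-3-acetoxy-2-(dibromomethylidene)hexanoate | CCC[C@@H](OC(C)=O)C(=C(Br)Br)C(=O)OC=C | intermediate
9 | (1R)-1-(4-bromo-5-methylidene-2-oxo-2,5-dihydrofuran-3-yl)butyl acetate | CCC[C@@H](OC(C)=O)C1=C(Br)C(=C)OC1=O | intermediate
10 | (1R)-1-[4,5-dibromo-5-(bromomethyl)-2-oxo-2,5-dihydrofuran-3-yl]butyl acetate (both C5 epimers, not isolated) | CCC[C@@H](OC(C)=O)C1=C(Br)C(Br)(CBr)OC1=O | intermediate
11 | (1R)-1-[(5Z)-4-bromo-5-(bromomethylidene)-2-oxo-2,5-dihydrofuran-3-yl]butyl acetate | CCC[C@@H](OC(C)=O)C1=C(Br)/C(=C/Br)OC1=O | target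

Total step count: 8. Longest linear sequence: 8 steps (from 1 and 2).

Steps most likely to fail

Step 7. The alkylpalladium formed after ring closure may expel the ring carboxylate (β-acyloxy elimination, which reopens the ring) instead of hydride. Closure may also occur in the 6-endo sense, or zerovalent palladium may insert into the remaining C–Br bond of the product. The fallback closes the same C4–C5 bond by a radical instead of an organopalladium. It sets out from 8: slow addition of Bu3SnH (1.1 equiv) and AIBN in benzene at 80 °C (5 mM) generates the α-bromovinyl radical, whose 5-exo-trig cyclisation onto the vinyl ester and hydrogen transfer should give the methyl lactone (1R)-1-[(5RS)-4-bromo-5-methyl-2-oxo-2,5-dihydrofuran-3-yl]butyl acetate F1. NBS with AIBN in PhCF3 at 80 °C should brominate the doubly activated C5–H to the bromolactone (1R)-1-[(5RS)-4,5-dibromo-5-methyl-2-oxo-2,5-dihydrofuran-3-yl]butyl acetate F2. Et3N in CH2Cl2 at 0 °C then eliminates HBr toward the methyl group, and the route is rejoined at 9.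

Step 4. Enolisation of the α-acetoxy ketone 5 in the presence of the ylide or ZnBr2 may erode the C1′ configuration, or olefination of the hindered carbonyl may stall. The fallback sets the stereocentre after the olefination, by reagent-controlled reduction. It sets out from 3, which can then be made without the chiral ligand. Dess–Martin periodinane should give the diazo ketoester tert-butyl 2-diazo-3-oxohexanoate F3, and dimethyldioxirane the tricarbonyl tert-butyl 2,3-dioxohexanoate F4. CBr4/PPh3/Zn should olefinate the central, most electrophilic carbonyl to the enone tert-butyl 2-(dibromomethylidene)-3-oxohexanoate F5. Corey–Bakshi–Shibata reduction ((S)-2-methyl-CBS-oxazaborolidine, catecholborane, toluene, −78 °C) should give the allylic alcohol tert-butyl (3R)-2-(dibromomethylidene)-3-hydroxyhexanoate F6. Ac2O/pyridine then returns to 6.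

Step 6. Vinyl acetate may reduce the divalent palladium catalyst to zerovalent palladium, which then consumes the C–Br bonds, or exchange at the hindered acid may be slow. The fallback acylates an enolate oxygen without a transition metal. It sets out from 7: (COCl)2 and DMF (cat.) in CH2Cl2 should give the acid chloride (3R)-3-acetoxy-2-(dibromomethylidene)hexanoyl chloride F7. This is added at −78 °C to lithium ethenolate (from n-BuLi and THF, 35 °C), and O-acylation returns to 8.

Further compounds
F1 | step 7 | (1R)-1-[(5RS)-4-bromo-5-methyl-2-oxo-2,5-dihydrofuran-3-yl]butyl acetate | CCC[C@@H](OC(C)=O)C1=C(Br)C(C)OC1=O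
F2 | step 7 | (1R)-1-[(5RS)-4,5-dibromo-5-methyl-2-oxo-2,5-dihydrofuran-3-yl]butyl acetate | CCC[C@@H](OC(C)=O)C1=C(Br)C(C)(Br)OC1=O
F3 | step 4 | tert-butyl 2-diazo-3-oxohexanoate | CCCC(=O)C(=[N+]=[N-])C(=O)OC(C)(C)C
F4 | step 4 | tert-butyl 2,3-dioxohexanoate | CCCC(=O)C(=O)C(=O)OC(C)(C)C
F5 | step 4 | tert-butyl 2-(dibromomethylidene)-3-oxohexanoate | CCCC(=O)C(=C(Br)Br)C(=O)OC(C)(C)C
F6 | step 4 | tert-butyl (3R)-2-(dibromomethylidene)-3-hydroxyhexanoate | CCC[C@@H](O)C(=C(Br)Br)C(=O)OC(C)(C)C
F7 | step 6 | (3R)-3-acetoxy-2-(dibromomethylidene)hexanoyl chloride | CCC[C@@H](OC(C)=O)C(=C(Br)Br)C(Cl)=O
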